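Ring B (C5–C6–C7–C8–C9–C10) is disconnected at C9–C10. C10 is at once the 2-position of the dihydrobenzofuran and the ring B neighbour of C9, and C1 is its benzylic 3-position; a C9 ketyl tethered to quaternary C5 can therefore add to an aromatic benzofuran. One SmI2 step forms C9–C10, closes ring B, dearomatises the furan and sets C10, C1 and C9. The precursor is a 1,3-dimethoxy-tetrahydrodibenzofuran carrying the cis C4/C5 methyl pair and a butanal chain on C5, assembled from a conjugate addition–allylation ketone and a symmetric aryloxyamine. The cyclopropane, dione and chalcone are added afterwards.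

Key step: step 5

Remarks on the chemistry (assumptions):
- Locants: ring A = C10–C1–C2–C3–C4–C5, ring B = C5–C6–C7–C8–C9–C10; C14 and C15 are the methyl groups on C5 and C4; C11 is the cyclopropane carbon with its two methyl groups. Aryl carbons: C1′ (acylated at the end), C2′ (carries the ring oxygen bonded to C10), C3′ (bonded to C1), C4′ (OMe), C5′ (H), C6′ (OMe, finally OH). The "ring A face" of ring B is the face on which C1 and C4 lie; O–C10 and C14 lie on the other face.
- 2-Methylcyclohex-2-en-1-one is used as the six-membered enone, CC1=CCCCC1=O, since only a cyclohexenone can become ring A.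
- The butanal chain is built by allylation and hydroformylation, because a homoallylic halide is a poor electrophile for a hindered enolate that must form a quaternary centre.
- The C9 carbinols of 12, 19 and 20 are drawn as single epimers; either epimer serves, because C9 is oxidised in steps 6 and 11.

Step 1
Reactants: 1 2-methylcyclohex-2-en-1-one; 2 allyl iodide (3-iodoprop-1-ene)
Product: 4 (2S,3R)-2-allyl-2,3-dimethylcyclohexan-1-one, via aluminium enolate 3 (not isolated)
Conditions: Me3Al, Cu(O2C-C4H3S) (copper thiophene-2-carboxylate, 2 mol %), BINOL-derived phosphoramidite ligand (4 mol %, the enantiomer that gives 3R), Et2O, −30 °C; then MeLi, THF/HMPA, 2, −30 → 0 °C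
Reagents that add atoms: trimethylaluminium, C[Al](C)C
Why: Copper-catalysed asymmetric conjugate addition of Me3Al sets the methyl-bearing centre (3R, later C4) under ligand control, and the enolate, activated as its lithium aluminate, is allylated (enolate alkylation) on the face opposite the adjacent methyl group, which places the two methyl groups cis and fixes the quaternary centre (2S, later C5).

Step 2
Reactants: 5 1-bromo-3,5-dimethoxybenzene; 6 ethyl (E)-N-hydroxyacetimidate
Product: 7 ethyl (E)-N-(3,5-dimethoxyphenoxy)acetimidate
Conditions: [Pd(allyl)Cl]2 (1 mol %), t-BuBrettPhos (2.5 mol %), Cs2CO3, toluene, 65 °C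
Reagents that add atoms: none
Why: Palladium-catalysed C–O cross-coupling of an aryl bromide with the hydroxyl group of the acetohydroximate gives a stable O-arylhydroxylamine equivalent from a symmetric arene, so that no regiochemical question arises in the annulation that follows.

Step 3
Reactants: 4 (2S,3R)-2-allyl-2,3-dimethylcyclohexan-1-one; 7 ethyl (E)-N-(3,5-dimethoxyphenoxy)acetimidate
Product: 10 (6S,7R)-6-allyl-1,3-dimethoxy-6,7-dimethyl-6,7,8,9-tetrahydrodibenzo[b,d]furan, via aryloxyamine 8 (not isolated), via O-aryl oxime 9 (not isolated)
Conditions: HCl (4 M in 1,4-dioxane), H2O (2 equiv), 25 → 90 °C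
Reagents that add atoms: none
Why: Acid hydrolyses the imidate to the aryloxyamine, which condenses with the ketone, and the O-aryl oxime then undergoes the oxygen analogue of the Fischer indole synthesis ([3,3]-sigmatropic rearrangement, cyclisation, loss of ammonia); the ene-hydroxylamine can form only towards the CH2 group because the other α-carbon is quaternary, both ortho positions of the aryl ring are equivalent, and no stereocentre is touched.

Step 4
Reactants: 10 (6S,7R)-6-allyl-1,3-dimethoxy-6,7-dimethyl-6,7,8,9-tetrahydrodibenzo[b,d]furan
Product: 11 4-[(6S,7R)-1,3-dimethoxy-6,7-dimethyl-6,7,8,9-tetrahydrodibenzo[b,d]furan-6-yl]butanal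
Conditions: Rh(acac)(CO)2 (1 mol %), BIPHEPHOS (2 mol %), CO/H2 (1:1, 10 bar), toluene, 70 °C
Reagents that add atoms: carbon monoxide, [C-]#[O+]
Why: Rhodium-catalysed hydroformylation with a wide-bite-angle diphosphite is strongly linear-selective for a monosubstituted alkene next to a quaternary carbon and adds the one carbon (C9) that completes the butanal chain without touching the tetrasubstituted furan double bond.

Step 5
Reactants: 11 4-[(6S,7R)-1,3-dimethoxy-6,7-dimethyl-6,7,8,9-tetrahydrodibenzo[b,d]furan-6-yl]butanal
Product: 12 tetracyclic C9 alcohol (ring B closed; cis-fused 4′,6′-dimethoxy-dihydrobenzofuran with O–C10 cis to the C14 methyl and H1 cis to C9; 9-OH trans to the ring oxygen)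
Conditions: SmI2 (2.5 equiv), HMPA (18 equiv), t-BuOH (5 equiv), THF, 25 °C, slow addition of 11 at high dilution; aq. NH4Cl
Reagents that add atoms: none
Why: Divalent samarium, made strongly reducing by HMPA, gives the C9 ketyl, which adds to C10 (the furan 2-position) because this leaves the unpaired electron on benzylic C1; a second SmI2 reduces that radical and t-BuOH protonates C1. The closest known reaction type is the SmI2/HMPA ketyl–(hetero)arene dearomatising cyclisation established for indoles, naphthalenes and benzene rings. Ring B (C5–C6–C7–C8–C9–C10) closes in the 6-exo-trig mode through a chair-like transition state. C10 is controlled by the tether, since the four-atom chain on quaternary C5 reaches the adjacent C10 only from the face on which C6 lies, so O–C10 ends cis to the C14 methyl; C1 is controlled by ring strain, protonation giving only the cis-fused dihydrofuran (H1 cis to C9); C9 should place its HMPA-solvated O–Sm group away from the ring oxygen (hydroxyl trans to O–C10) and is erased in step 6 in any case. The step needs reduction of the aldehyde only, cyclisation faster than pinacol coupling, and protonation at C1 faster than expulsion of the C10 aryloxide; the arene and its ethers are beyond the reach of SmI2, slow addition at high dilution suppresses dimerisation, and the excess alcohol together with the poor overlap between the benzylic carbanion orbital and the in-plane C10–O bond disfavours ring opening.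

Step 6
Reactants: 12 tetracyclic C9 alcohol
Product: 13 tetracyclic C9 ketone
Conditions: Dess–Martin periodinane, NaHCO3, CH2Cl2, 0 → 25 °C
Reagents that add atoms: none
Why: Dess–Martin oxidation converts the hindered secondary alcohol into the ketone under buffered, non-basic conditions, removes the C9 stereocentre and cannot epimerise the neighbouring centre because C10 is quaternary.

Step 7
Reactants: 13 tetracyclic C9 ketone
Product: 15 diosphenol (8-hydroxy-7-en-9-one), via C8 hydroperoxide 14 (not isolated)
Conditions: KOt-Bu (3 equiv), O2 (1 atm), THF/t-BuOH, −20 → 0 °C; aq. HCl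
Reagents that add atoms: dioxygen, O=O
Why: Enolate autoxidation works here because the ketone can enolise only towards C8, the C8 hydroperoxide loses water to the 8,9-dione, and the dione rests as the diosphenol since only C7 carries hydrogen next to it.

Step 8
Reactants: 15 diosphenol (8-hydroxy-7-en-9-one)
Product: 18 6-ene-8,9-dione, via C7 selenide 16 (not isolated), via C7 selenoxide 17 (not isolated)
Conditions: PhSeCl, pyridine, CH2Cl2, 0 °C; then mCPBA (1.05 equiv), −78 → 0 °C
Reagents that add atoms: none
Why: The enol carbon C7 is selenenylated and the derived selenoxide undergoes syn-elimination (selenoxide elimination) towards C6, the only neighbouring carbon that carries hydrogen, under conditions that spare the electron-rich arene and its benzylic C1–H.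

Step 9
Reactants: 18 6-ene-8,9-dione
Product: 19 6-ene-8,9-diol (both hydroxyls on the ring A face)
Conditions: NaBH4, CeCl3·7H2O, MeOH/THF, −78 → −20 °C
Reagents that add atoms: none
Why: Luche reduction is 1,2-selective for the enone carbonyl and should deliver the small hydride to C8 from the convex face of the cis-fused bicycle (the face of O–C10 and C14, ring A hanging over the other), which places the C8 hydroxyl on the ring A face; C9 is reduced in the same pot and its configuration is irrelevant because it is re-oxidised in step 11.

Step 10
Reactants: 19 6-ene-8,9-diol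
Product: 20 cyclopropyl diol (6,7-isopropylidene bridge cis to the C8 hydroxyl, trans to C14 and to the ring oxygen)
Conditions: Et2Zn (6 equiv), CH2Cl2, −40 °C (zinc alkoxide first); then 2,2-diiodopropane (4 equiv), −40 → 0 °C
Reagents that add atoms: 2,2-diiodopropane, CC(C)(I)I
Why: In this hydroxyl-directed Simmons–Smith-type gem-dimethylcyclopropanation the C8 zinc alkoxide delivers the CMe2 unit of the zinc carbenoid to C6=C7 on its own face, so the cyclopropane forms cis to the C8 oxygen, on the ring A face and trans to the C14 methyl and the ring oxygen, which sets C6 and C7 as in the target without relying on the facial bias of the bicycle.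

Step 11
Reactants: 20 cyclopropyl diol
Product: 21 cyclopropyl 8,9-dione (4′,6′-dimethoxy-dihydrobenzofuran-fused aristolane-8,9-dione)
Conditions: IBX (5 equiv), DMSO, 25 → 40 °C
Reagents that add atoms: none
Why: IBX oxidises both carbinols of the 1,2-diol to the 1,2-dione without C–C cleavage and under neutral conditions, so the transient 9-hydroxy-8-ketone cannot lose the β-aryloxy group by base-induced elimination, and C6 and C7 are untouched because a cis-fused three-membered ring cannot epimerise at one carbon.

Step 12
Reactants: 21 cyclopropyl 8,9-dione; 22 (E)-4-methoxycinnamic acid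
Product: 24 1′-[(E)-4-methoxycinnamoyl] derivative of 21 (6′-O-methyl ether of the target), via mixed anhydride 23 (not isolated)
Conditions: 22, (CF3CO)2O, CH2Cl2, 0 °C; then 21, 0 → 25 °C
Reagents that add atoms: none
Why: Friedel–Crafts acylation with the mixed trifluoroacetic anhydride needs no metal Lewis acid, which spares the cyclopropyl dione, and should go to C1′ and not to C5′ because C1′ lies between the tied-back ring oxygen and one methoxy group whereas C5′ is flanked by two methoxy groups, one of them pushed towards it by the C1 substituent; the E-alkene is retained.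

Step 13
Reactants: 24 6′-O-methyl ether of the target
Product: 25 CNP0121765.1 (target)
Conditions: BCl3 (1.5 equiv), CH2Cl2, −78 → −30 °C; aq. NaHCO3
Reagents that add atoms: none
Why: In this chelation-controlled demethylation BCl3 binds the aryl ketone and the ortho methoxy oxygen at C6′ in a six-membered chelate and cleaves only that methyl ether, while the para C4′ methoxy, the anisole methoxy and the ring ether (whose alkyl carbon C10 is quaternary) are left intact.

Compound list
1 | 2-methylcyclohex-2-en-1-one | CC1=CCCCC1=O | starting material
2 | allyl iodide | C=CCI | starting material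
3 | dimethylaluminium (3R)-2,3-dimethylcyclohex-1-en-1-olate | C[Al](C)OC1=C(C)[C@H](C)CCC1 | intermediate (not isolated)
4 | (2S,3R)-2-allyl-2,3-dimethylcyclohexan-1-one | O=C1CCC[C@@H](C)[C@]1(C)CC=C | intermediate
5 | 1-bromo-3,5-dimethoxybenzene | COc1cc(Br)cc(OC)c1 | starting material
6 | ethyl (E)-N-hydroxyacetimidate | CCO/C(C)=N/O | starting material
7 | ethyl (E)-N-(3,5-dimethoxyphenoxy)acetimidate | CCO/C(C)=N/Oc1cc(OC)cc(OC)c1 | intermediate
8 | O-(3,5-dimethoxyphenyl)hydroxylamine | NOc1cc(OC)cc(OC)c1 | intermediate (not isolated)
9 | (E)-O-(3,5-dimethoxyphenyl) oxime of 4 | COc1cc(OC)cc(O/N=C2\CCC[C@@H](C)[C@]2(C)CC=C)c1 | intermediate (not isolated)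
10 | (6S,7R)-6-allyl-1,3-dimethoxy-6,7-dimethyl-6,7,8,9-tetrahydrodibenzo[b,d]furan | COc1cc(OC)c2c(c1)oc1c2CC[C@@H](C)[C@]1(C)CC=C | intermediate
11 | 4-[(6S,7R)-1,3-dimethoxy-6,7-dimethyl-6,7,8,9-tetrahydrodibenzo[b,d]furan-6-yl]butanal | COc1cc(OC)c2c(c1)oc1c2CC[C@@H](C)[C@]1(C)CCCC=O | intermediate
12 | tetracyclic C9 alcohol (O–C10 cis to C14, H1 cis to C9, 9-OH trans to ring O) | COc1cc(OC)c2c(c1)O[C@]13[C@@H](O)CCC[C@@]1(C)[C@H](C)CC[C@H]23 | intermediate
13 | tetracyclic C9 ketone | COc1cc(OC)c2c(c1)O[C@]13C(=O)CCC[C@@]1(C)[C@H](C)CC[C@H]23 | intermediate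
14 | C8 hydroperoxide of 13 (C8 epimers) | COc1cc(OC)c2c(c1)O[C@]13C(=O)C(OO)CC[C@@]1(C)[C@H](C)CC[C@H]23 | intermediate (not isolated)
15 | diosphenol (8-hydroxy-7-en-9-one) | COc1cc(OC)c2c(c1)O[C@]13C(=O)C(O)=CC[C@@]1(C)[C@H](C)CC[C@H]23 | intermediate
16 | 7-phenylselanyl-8,9-dione (C7 epimers) | COc1cc(OC)c2c(c1)O[C@]13C(=O)C(=O)C([Se]c4ccccc4)C[C@@]1(C)[C@H](C)CC[C@H]23 | intermediate (not isolated)
17 | 7-phenylseleninyl-8,9-dione (selenoxide) | COc1cc(OC)c2c(c1)O[C@]13C(=O)C(=O)C([Se](=O)c4ccccc4)C[C@@]1(C)[C@H](C)CC[C@H]23 | intermediate (not isolated)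
18 | 6-ene-8,9-dione | COc1cc(OC)c2c(c1)O[C@]13C(=O)C(=O)C=C[C@@]1(C)[C@H](C)CC[C@H]23 | intermediate
19 | 6-ene-8,9-diol (hydroxyls on the ring A face) | COc1cc(OC)c2c(c1)O[C@]13[C@@H](O)[C@@H](O)C=C[C@@]1(C)[C@H](C)CC[C@H]23 | intermediate
20 | cyclopropyl 8,9-diol (cyclopropane cis to the hydroxyls) | COc1cc(OC)c2c(c1)O[C@]13[C@@H](O)[C@@H](O)[C@@H]4[C@@H](C4(C)C)[C@@]1(C)[C@H](C)CC[C@H]23 | intermediate
21 | cyclopropyl 8,9-dione | COc1cc(OC)c2c(c1)O[C@]13C(=O)C(=O)[C@@H]4[C@@H](C4(C)C)[C@@]1(C)[C@H](C)CC[C@H]23 | intermediate
22 | (E)-4-methoxycinnamic acid | COc1ccc(/C=C/C(=O)O)cc1 | starting material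
23 | (E)-4-methoxycinnamic trifluoroacetic anhydride | COc1ccc(/C=C/C(=O)OC(=O)C(F)(F)F)cc1 | intermediate (not isolated)
24 | 6′-O-methyl ether of the target | COc1ccc(/C=C/C(=O)c2c(OC)cc(OC)c3c2O[C@]24C(=O)C(=O)[C@@H]5[C@@H](C5(C)C)[C@@]2(C)[C@H](C)CC[C@H]34)cc1 | intermediate
25 | CNP0121765.1 | COc1ccc(/C=C/C(=O)c2c(O)cc(OC)c3c2O[C@]24C(=O)C(=O)[C@@H]5[C@@H](C5(C)C)[C@@]2(C)[C@H](C)CC[C@H]34)cc1 | target

Total step count: 13. Longest linear sequence: 12 steps (steps 1 and 3 to 13; step 2 is a one-step branch).

The three steps most likely to fail

Risk 1, step 5. After electron transfer the ketyl may dimerise or be reduced to the primary alcohol before it adds to the fully substituted, electron-rich C10. The trialkoxy-substituted benzylic radical may also resist the second reduction, or the C1 carbanion may expel the C10 aryloxide and reopen the furan. The fallback replaces the radical anion by a neutral acyl radical and the carbanion by hydrogen-atom transfer. It sets out from aldehyde 11, which is oxidised (NaClO2, NaH2PO4, 2-methylbut-2-ene, t-BuOH/H2O) to the carboxylic acid F1 and converted with PhSeSePh and PBu3 into the Se-phenyl selenoester F2. Slow addition of Bu3SnH and AIBN in benzene at 80 °C should generate the C9 acyl radical, which closes ring B by the same 6-exo-trig addition to C10 from the face of the C5 tether. The benzylic C1 radical is then quenched by the stannane to the cis-fused ring. This gives ketone 13 directly, where the route is rejoined.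

Risk 2, step 10. The gem-dimethyl zinc carbenoid may decompose by hydrogen shift to propene faster than it is transferred to the hindered C6=C7 bond on the ring A face, and delivery is misdirected if hydride addition in step 9 did not place the C8 hydroxyl on that face.

Risk 3, step 12. Acylation may compete at C5′ (poor regioselectivity), and the trifluoroacetic acid set free may open the gem-dimethylcyclopropyl ketone. The fallback replaces electrophilic acylation by cross-coupling under neutral to mildly basic conditions. It sets out from 21, which is iodinated with N-iodosuccinimide (MeCN, 0 °C) to the 1′-iodide F3, a stage at which the regiochemistry can be secured by separation. Carbonylative Suzuki–Miyaura coupling with (E)-2-(4-methoxyphenyl)vinylboronic acid (PdCl2(dppf), CO 1 atm, K2CO3, anisole, 80 °C) should then give 24, where the route is rejoined.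

Further compounds
F1 | step 5 | 4-[(6S,7R)-1,3-dimethoxy-6,7-dimethyl-6,7,8,9-tetrahydrodibenzo[b,d]furan-6-yl]butanoic acid | COc1cc(OC)c2c(c1)oc1c2CC[C@@H](C)[C@]1(C)CCCC(=O)O
F2 | step 5 | Se-phenyl 4-[(6S,7R)-1,3-dimethoxy-6,7-dimethyl-6,7,8,9-tetrahydrodibenzo[b,d]furan-6-yl]butaneselenoate | COc1cc(OC)c2c(c1)oc1c2CC[C@@H](C)[C@]1(C)CCCC(=O)[Se]c1ccccc1
F3 | step 12 | 1′-iodo derivative of cyclopropyl dione 21 | COc1cc(OC)c2c(c1I)O[C@]13C(=O)C(=O)[C@@H]4[C@@H](C4(C)C)[C@@]1(C)[C@H](C)CC[C@H]23
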